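**Plan**

- Retrosynthesis: after removing seven benzyl groups and returning the ketone to a silyl carbinol, ring D is cut at C4'–C5', C6'–C1' and C3'–C4' into a 2,3,4-trisubstituted 3-benzyloxycyclobutenone and 1-methoxypropyne. The cyclobutenone is cut at C1–C2 and C3–C4 into a catechin-derived aldoketene and a benzyloxyalkyne.
- Enabling feature: ring D is a hexasubstituted 3-methoxyphenol. The free C4'–OH is meta to C6'–OCH3 with C5'–CH3 between them, and C1' (acyl carbon), C2' (O) and C3' (CH2 bridge) complete the ring. This is the substitution imprint of a vinylketene plus methoxyalkyne benzannulation.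
- Forward: rings A, B and C come intact from (+)-catechin (perbenzylation, C8 bromination, Negishi chain extension). The four-membered ring is closed by a ketene–ynol ether [2+2] cycloaddition, and ring D is then built from it by the benzannulation. Benzylation, desilylation, oxidation and hydrogenolysis finish the synthesis.
- Stereochemistry: flavan C2 and C3 are those of (+)-catechin, and the side-chain (R) centre is that of (R)-2-methylbutanoic acid. No other stereocentre reaches the target.

Key step: step 14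

**Remarks on the chemistry**

- PBC-8-yl stands for (2R,3S)-3,5,7-tris(benzyloxy)-2-[3,4-bis(benzyloxy)phenyl]chroman-8-yl. Ring D locants are C1' (side-chain carbon), C2' (O), C3' (CH2 bridge), C4' (O), C5' (CH3), C6' (OCH3).
- The side-chain carbinol carbon (compounds 17, 18, 23–30) and ring carbon C4 of cyclobutenone 23 are carried as epimer mixtures. Both centres become sp2 (steps 14 and 17), so no separation is planned.
- (R)-2-Methylbutanoic acid and (3-ethoxy-3-oxopropyl)zinc bromide solution are assumed to be purchasable.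

**Route**

Step 1
Reactants: 1 (+)-catechin
Product: 2 5,7-di-O-benzyl-2-[3,4-bis(benzyloxy)phenyl]chroman-3-ol (tetra-O-benzylcatechin)
Conditions: BnBr (4.4 equiv), K2CO3, DMF, 0 °C → rt
Reagents that add atoms: benzyl bromide, BrCc1ccccc1
Why: Williamson etherification with a carbonate base alkylates only the four phenols, and the mild conditions leave the secondary 3-OH free and C2 unepimerised.

Step 2
Reactants: 2 tetra-O-benzylcatechin
Product: 3 3,5,7-tri-O-benzyl-2-[3,4-bis(benzyloxy)phenyl]chromane (penta-O-benzylcatechin)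
Conditions: NaH, BnBr, DMF, 0 °C → rt
Reagents that add atoms: benzyl bromide, BrCc1ccccc1
Why: Williamson benzylation of the sodium alkoxide puts the same hydrogenolysable group on every oxygen, so one final step can unmask all of them.

Step 3
Reactants: 3 penta-O-benzylcatechin
Product: 4 8-bromo-penta-O-benzylcatechin (PBC-8-yl bromide)
Conditions: NBS, CH2Cl2, −78 °C → rt
Reagents that add atoms: N-bromosuccinimide, BrN1C(=O)CCC1=O
Why: Electrophilic aromatic bromination of the 5,7-dialkoxy ring A of O-benzylated catechins occurs at C8 in preference to C6 at low temperature, the established regioselectivity for this substrate class.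

Step 4
Reactants: 4 PBC-8-yl bromide; 5 (3-ethoxy-3-oxopropyl)zinc bromide
Product: 6 ethyl 3-(PBC-8-yl)propanoate
Conditions: Pd(OAc)2 (5 mol %), SPhos (10 mol %), THF, 60 °C
Reagents that add atoms: none
Why: Negishi cross-coupling of the ester-stabilised zinc homoenolate installs the three-carbon chain in one step; the bulky electron-rich biarylphosphine promotes oxidative addition into the hindered di-ortho-alkoxy aryl bromide and reductive elimination ahead of β-hydride loss.

Step 5
Reactants: 6 ethyl 3-(PBC-8-yl)propanoate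
Product: 7 3-(PBC-8-yl)propanoic acid
Conditions: LiOH·H2O, THF/MeOH/H2O, 45 °C; then dilute HCl to pH 3
Reagents that add atoms: lithium hydroxide, [Li+].[OH-]
Why: Ester saponification by acyl–oxygen cleavage, to which benzyl ethers and the flavan stereocentres are inert.

Step 6
Reactants: 7 3-(PBC-8-yl)propanoic acid
Product: 8 3-(PBC-8-yl)propanoyl chloride
Conditions: (COCl)2, cat. DMF, CH2Cl2, 0 °C → rt; concentrate and use crude
Reagents that add atoms: oxalyl chloride, ClC(=O)C(=O)Cl
Why: Chloroiminium-catalysed acid chloride formation; both ring positions ortho to the chain (C7 and C8a) are substituted, so intramolecular Friedel–Crafts acylation cannot compete.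

Step 7
Reactants: 9 (R)-2-methylbutanoic acid
Product: 10 (R)-2-methylbutan-1-ol
Conditions: LiAlH4, Et2O, 0 °C → reflux; aqueous NaOH work-up
Reagents that add atoms: none
Why: Hydride reduction proceeds through the carboxylate and aluminium alkoxide, neither of which enolises, so the α-stereocentre is retained.

Step 8
Reactants: 10 (R)-2-methylbutan-1-ol
Product: 11 (R)-2-methylbutanal
Conditions: TEMPO (1 mol %), KBr (10 mol %), aq. NaOCl, NaHCO3, CH2Cl2, 0 °C; use at once
Reagents that add atoms: none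
Why: The TEMPO-catalysed hypochlorite (Anelli) oxidation stops at the aldehyde in a buffered two-phase medium in which α-branched aldehydes of this type keep their configuration.

Step 9
Reactants: 12 trichloroethylene; 13 benzyl alcohol
Product: 14 benzyl (E)-1,2-dichlorovinyl ether
Conditions: KH, THF, 0 °C; then 12, −50 °C → rt
Reagents that add atoms: none
Why: Alkoxide-induced dehydrochlorination of trichloroethylene followed by anti addition of the alkoxide to the resulting chloroalkyne gives the E-dichlorovinyl ether, the standard entry to ynol ethers.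

Step 10
Reactants: 14 benzyl (E)-1,2-dichlorovinyl ether; 11 (R)-2-methylbutanal
Product: 17 (4R)-1-(benzyloxy)-4-methylhex-1-yn-3-ol (epimers at C3), via benzyloxy(chloro)acetylene 15 (not isolated), via lithium benzyloxyacetylide 16 (not isolated)
Conditions: n-BuLi (2.3 equiv), THF, −78 °C; then 11, −78 °C; aq. NH4Cl; crude product kept cold and base-washed
Reagents that add atoms: none
Why: Elimination of HCl then chlorine–lithium exchange gives the lithium alkoxyacetylide, which adds to the aldehyde carbonyl at −78 °C faster than it deprotonates the α-carbon; the new carbinol centre forms unselectively and is later oxidised away.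

Step 11
Reactants: 17 (4R)-1-(benzyloxy)-4-methylhex-1-yn-3-ol
Product: 18 (4R)-1-(benzyloxy)-3-(tert-butyldimethylsilyloxy)-4-methylhex-1-yne (epimers at C3)
Conditions: TBSCl, imidazole, DMF, 0 °C → rt
Reagents that add atoms: tert-butyldimethylsilyl chloride, CC(C)(C)[Si](C)(C)Cl
Why: Imidazole-mediated silylation keeps the medium basic, which avoids the acid-triggered Meyer–Schuster rearrangement and hydration open to a hydroxy ynol ether.

Step 12
Reactants: 19 chloroacetaldehyde dimethyl acetal
Product: 21 1-methoxyprop-1-yne, via sodium methoxyacetylide 20 (not isolated)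
Conditions: NaNH2 (3.1 equiv), liq. NH3, −33 °C; then MeI; evaporate NH3, distil
Reagents that add atoms: iodomethane, CI
Why: Amide-induced loss of methanol and HCl from the chloroacetal with deprotonation gives the sodium alkoxyacetylide, which is C-methylated by SN2 in liquid ammonia, the classical one-flask alkoxyalkyne synthesis.

Step 13
Reactants: 8 3-(PBC-8-yl)propanoyl chloride; 18 benzyl ynol ether
Product: 23 3-(benzyloxy)-2-[(2R)-1-(tert-butyldimethylsilyloxy)-2-methylbutyl]-4-(PBC-8-ylmethyl)cyclobut-2-en-1-one (epimers at the carbinol carbon and C4), via aldoketene 22 (not isolated)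
Conditions: Et3N (1.5 equiv), CH2Cl2, 0 °C → rt; 8 added slowly to 18 (2 equiv)
Reagents that add atoms: none
Why: Dehydrochlorination gives the aldoketene, whose electrophilic carbonyl carbon is attacked by the nucleophilic alkyl-bearing carbon of the ynol ether in a ketene–alkoxyalkyne [2+2] cycloaddition, so the benzyloxy carbon ends up β to the carbonyl and the catechin-methyl group at C4; slow addition keeps the ketene dilute against dimerisation.

Step 14
Reactants: 23 cyclobutenone; 21 1-methoxyprop-1-yne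
Product: 28 ring D phenol bearing C1' CH(OTBS)[(R)-sec-butyl] / C2' OBn / C3' CH2–PBC-8-yl / C4' OH / C5' CH3 / C6' OCH3, via vinylketene 24 (not isolated), via 4-vinylcyclobutenone 25 (not isolated), via dienylketene 26 (not isolated), via cyclohexa-2,4-dienone 27 (not isolated)
Conditions: 21 (4 equiv), toluene, 80 → 110 °C, sealed tube
Reagents that add atoms: none
Why: Heating opens 23 by conrotatory 4π electrocyclic cleavage of C1–C4 (CH2–PBC group rotating outward) to vinylketene 24, which adds 21 in a [2+2] cycloaddition to give 25 (forming C4'–C5' and C6'–C1'); a second 4π opening gives dienylketene 26, thermal 6π electrocyclisation forms C3'–C4' to give dienone 27, and tautomerisation delivers phenol 28. The closest known reaction is the Danheiser benzannulation of cyclobutenones with alkoxyalkynes. Ring D is closed by the disrotatory 6π electrocyclisation of the dienylketene, after the two intermolecular bonds have been made in the [2+2] step. No stereocentre is created: cyclobutenone C4 and the quaternary carbon of 25 both become aromatic carbons, and the flavan and side-chain centres are untouched under neutral thermal conditions, the latter being non-enolisable next to the silyl carbinol. The selectivity needed is the orientation of the [2+2] step, secured by polarity, since the nucleophilic methyl-bearing alkyne carbon bonds to the ketene carbonyl carbon and the methoxy carbon to the ketene α-carbon, which places OCH3 at C6' between C5'–CH3 and the side chain and the new OH at C4'. The methyl ynol ether has no β-hydrogen for retro-ene loss at this temperature and is used in excess so that capture of 24 outpaces its self-reaction.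

Step 15
Reactants: 28 ring D phenol
Product: 29 C4'-O-benzyl ether of 28
Conditions: BnBr, K2CO3, DMF, 50 °C
Reagents that add atoms: benzyl bromide, BrCc1ccccc1
Why: Williamson benzylation masks the phenol para to the carbinol, which would otherwise open quinone methide formation on desilylation and ring oxidation in step 17.

Step 16
Reactants: 29 benzyl ether
Product: 30 ring D carbinol (C1' CH(OH)[(R)-sec-butyl], epimers at the carbinol carbon)
Conditions: TBAF, THF, rt → 45 °C
Reagents that add atoms: none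
Why: Fluoride cleaves the Si–O bond under non-acidic conditions, so the electron-rich benzylic C–O bond is not ionised.

Step 17
Reactants: 30 ring D carbinol
Product: 31 hepta-O-benzyl ketone (C1' (R)-2-methylbutanoyl)
Conditions: Dess–Martin periodinane, NaHCO3, CH2Cl2, 0 °C → rt
Reagents that add atoms: none
Why: Dess–Martin oxidation of the benzylic alcohol under buffered neutral conditions converges both carbinol epimers to one ketone without enolising the adjacent stereocentre of the hindered aryl ketone.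

Step 18
Reactants: 31 hepta-O-benzyl ketone
Product: 32 CNP0299940.2 (target)
Conditions: H2 (1 atm), Pd(OH)2/C, THF/MeOH, rt
Reagents that add atoms: none
Why: Catalytic hydrogenolysis removes all seven benzyl ethers under neutral conditions that are standard for benzylated flavan-3-ols; the ortho-hydroxy aryl ketone that emerges is hydrogen-bonded and resists reduction, and no stereocentre is labile.

**Compound list**

1 | (+)-catechin, (2R,3S)-2-(3,4-dihydroxyphenyl)chromane-3,5,7-triol | O[C@H]1Cc2c(O)cc(O)cc2O[C@@H]1c1ccc(O)c(O)c1 | starting material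
2 | (2R,3S)-5,7-bis(benzyloxy)-2-[3,4-bis(benzyloxy)phenyl]chroman-3-ol | c1c(OCc2ccccc2)cc(OCc2ccccc2)c2c1O[C@H](c1ccc(OCc3ccccc3)c(OCc3ccccc3)c1)[C@@H](O)C2 | intermediate
3 | (2R,3S)-3,5,7-tris(benzyloxy)-2-[3,4-bis(benzyloxy)phenyl]chromane | c1c(OCc2ccccc2)cc(OCc2ccccc2)c2c1O[C@H](c1ccc(OCc3ccccc3)c(OCc3ccccc3)c1)[C@@H](OCc1ccccc1)C2 | intermediate
4 | (2R,3S)-8-bromo-3,5,7-tris(benzyloxy)-2-[3,4-bis(benzyloxy)phenyl]chromane | Brc1c(OCc2ccccc2)cc(OCc2ccccc2)c2c1O[C@H](c1ccc(OCc3ccccc3)c(OCc3ccccc3)c1)[C@@H](OCc1ccccc1)C2 | intermediate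
5 | (3-ethoxy-3-oxopropyl)zinc bromide | CCOC(=O)CC[Zn]Br | starting material
6 | ethyl 3-(PBC-8-yl)propanoate | CCOC(=O)CCc1c(OCc2ccccc2)cc(OCc2ccccc2)c2c1O[C@H](c1ccc(OCc3ccccc3)c(OCc3ccccc3)c1)[C@@H](OCc1ccccc1)C2 | intermediate
7 | 3-(PBC-8-yl)propanoic acid | OC(=O)CCc1c(OCc2ccccc2)cc(OCc2ccccc2)c2c1O[C@H](c1ccc(OCc3ccccc3)c(OCc3ccccc3)c1)[C@@H](OCc1ccccc1)C2 | intermediate
8 | 3-(PBC-8-yl)propanoyl chloride | ClC(=O)CCc1c(OCc2ccccc2)cc(OCc2ccccc2)c2c1O[C@H](c1ccc(OCc3ccccc3)c(OCc3ccccc3)c1)[C@@H](OCc1ccccc1)C2 | intermediate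
9 | (R)-2-methylbutanoic acid | CC[C@@H](C)C(=O)O | starting material
10 | (R)-2-methylbutan-1-ol | CC[C@@H](C)CO | intermediate
11 | (R)-2-methylbutanal | CC[C@@H](C)C=O | intermediate
12 | trichloroethylene | ClC=C(Cl)Cl | starting material
13 | benzyl alcohol | OCc1ccccc1 | starting material
14 | benzyl (E)-1,2-dichlorovinyl ether | Cl/C=C(/Cl)OCc1ccccc1 | intermediate
15 | benzyloxy(chloro)acetylene (formed in situ) | ClC#COCc1ccccc1 | intermediate
16 | lithium benzyloxyacetylide (formed in situ) | [Li]C#COCc1ccccc1 | intermediate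
17 | (4R)-1-(benzyloxy)-4-methylhex-1-yn-3-ol, both C3 epimers | CC[C@@H](C)C(O)C#COCc1ccccc1 | intermediate
18 | (4R)-1-(benzyloxy)-3-(tert-butyldimethylsilyloxy)-4-methylhex-1-yne, both C3 epimers | CC[C@@H](C)C(O[Si](C)(C)C(C)(C)C)C#COCc1ccccc1 | intermediate
19 | chloroacetaldehyde dimethyl acetal (2-chloro-1,1-dimethoxyethane) | COC(CCl)OC | starting material
20 | sodium methoxyacetylide (formed in situ) | [Na]C#COC | intermediate
21 | 1-methoxyprop-1-yne | CC#COC | intermediate
22 | 3-(PBC-8-yl)prop-1-en-1-one, the aldoketene (formed in situ) | O=C=CCc1c(OCc2ccccc2)cc(OCc2ccccc2)c2c1O[C@H](c1ccc(OCc3ccccc3)c(OCc3ccccc3)c1)[C@@H](OCc1ccccc1)C2 | intermediate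
23 | 3-(benzyloxy)-2-[(2R)-1-(tert-butyldimethylsilyloxy)-2-methylbutyl]-4-(PBC-8-ylmethyl)cyclobut-2-en-1-one, epimers at the carbinol carbon and C4 | CC[C@@H](C)C(O[Si](C)(C)C(C)(C)C)C1=C(OCc2ccccc2)C(Cc2c(OCc3ccccc3)cc(OCc3ccccc3)c3c2O[C@H](c2ccc(OCc4ccccc4)c(OCc4ccccc4)c2)[C@@H](OCc2ccccc2)C3)C1=O | intermediate
24 | vinylketene from ring opening of 23, CH2–PBC group trans to the ketene carbon (formed in situ) | CC[C@@H](C)C(O[Si](C)(C)C(C)(C)C)C(=C=O)/C(OCc1ccccc1)=C/Cc2c(OCc3ccccc3)cc(OCc3ccccc3)c3c2O[C@H](c2ccc(OCc4ccccc4)c(OCc4ccccc4)c2)[C@@H](OCc2ccccc2)C3 | intermediate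
25 | 3-methoxy-2-methyl-4-(silyloxyalkyl)-4-vinylcyclobut-2-en-1-one, the [2+2] adduct of 24 and 21 (formed in situ) | CC[C@@H](C)C(O[Si](C)(C)C(C)(C)C)C1(C(OC)=C(C)C1=O)/C(OCc1ccccc1)=C/Cc2c(OCc3ccccc3)cc(OCc3ccccc3)c3c2O[C@H](c2ccc(OCc4ccccc4)c(OCc4ccccc4)c2)[C@@H](OCc2ccccc2)C3 | intermediate
26 | dienylketene from ring opening of 25 (formed in situ) | CC[C@@H](C)C(O[Si](C)(C)C(C)(C)C)C(/C(OCc1ccccc1)=C/Cc2c(OCc3ccccc3)cc(OCc3ccccc3)c3c2O[C@H](c2ccc(OCc4ccccc4)c(OCc4ccccc4)c2)[C@@H](OCc2ccccc2)C3)=C(OC)/C(C)=C=O | intermediate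
27 | cyclohexa-2,4-dien-1-one from 6π closure of 26 (formed in situ) | CC[C@@H](C)C(O[Si](C)(C)C(C)(C)C)C1=C(OCc2ccccc2)C(Cc2c(OCc3ccccc3)cc(OCc3ccccc3)c3c2O[C@H](c2ccc(OCc4ccccc4)c(OCc4ccccc4)c2)[C@@H](OCc2ccccc2)C3)C(=O)C(C)=C1OC | intermediate
28 | ring D phenol: C1' CH(OTBS)[(R)-sec-butyl], C2' OBn, C3' CH2–PBC-8-yl, C4' OH, C5' CH3, C6' OCH3 | CC[C@@H](C)C(O[Si](C)(C)C(C)(C)C)c1c(OCc2ccccc2)c(Cc2c(OCc3ccccc3)cc(OCc3ccccc3)c3c2O[C@H](c2ccc(OCc4ccccc4)c(OCc4ccccc4)c2)[C@@H](OCc2ccccc2)C3)c(O)c(C)c1OC | intermediate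
29 | C4'-O-benzyl ether of 28 | CC[C@@H](C)C(O[Si](C)(C)C(C)(C)C)c1c(OCc2ccccc2)c(Cc2c(OCc3ccccc3)cc(OCc3ccccc3)c3c2O[C@H](c2ccc(OCc4ccccc4)c(OCc4ccccc4)c2)[C@@H](OCc2ccccc2)C3)c(OCc2ccccc2)c(C)c1OC | intermediate
30 | ring D carbinol: C1' CH(OH)[(R)-sec-butyl], C2' and C4' OBn, C5' CH3, C6' OCH3 | CC[C@@H](C)C(O)c1c(OCc2ccccc2)c(Cc2c(OCc3ccccc3)cc(OCc3ccccc3)c3c2O[C@H](c2ccc(OCc4ccccc4)c(OCc4ccccc4)c2)[C@@H](OCc2ccccc2)C3)c(OCc2ccccc2)c(C)c1OC | intermediate
31 | hepta-O-benzyl ketone: C1' (R)-2-methylbutanoyl | CC[C@@H](C)C(=O)c1c(OCc2ccccc2)c(Cc2c(OCc3ccccc3)cc(OCc3ccccc3)c3c2O[C@H](c2ccc(OCc4ccccc4)c(OCc4ccccc4)c2)[C@@H](OCc2ccccc2)C3)c(OCc2ccccc2)c(C)c1OC | intermediate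
32 | CNP0299940.2 | CC[C@@H](C)C(=O)c1c(O)c(Cc2c(O)cc(O)c3c2O[C@H](c2ccc(O)c(O)c2)[C@@H](O)C3)c(O)c(C)c1OC | target

**Step count and risks**

Total: 18 steps. Longest linear sequence: 12 steps from (+)-catechin (steps 1–6 and 13–18).

Steps most likely to fail:

1. Step 14. The donor-stabilised 3-alkoxycyclobutenone may ring-open sluggishly, and the hindered α-branched vinylketene may be captured by the internal ynol ether more slowly than it oligomerises or acylates the product phenol. Fallback, setting out from 23: the cyclobutenone would be heated in toluene with the more nucleophilic ketenophile triisopropyl(prop-1-yn-1-yloxy)silane F1, made from ethyl acetate by Kowalski ester homologation with TIPSCl trapping. This should give the C6' silyl ether phenol F2 with the same three bonds formed. Benzylation (BnBr, K2CO3, DMF) would give the C4' benzyl ether F3, and TBAF would remove both silyl groups to give the C6' phenol carbinol F4. Methylation of the phenol alone (MeI, K2CO3, acetone) returns to the route at 30.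

2. Step 13. Ketene dimerisation, and hydrochloride-promoted decomposition or [3,3]-sigmatropic rearrangement of the benzyl ynol ether, may outrun cycloaddition to the hindered internal alkyne. Fallback, setting out from 4: the ketene would be generated under neutral, amine-free conditions by Wolff rearrangement. Coupling of 4 with the Reformatsky reagent BrZnCH2CO2Et (Pd(OAc)2, SPhos) would give ethyl 2-(PBC-8-yl)acetate F5. Saponification would give 2-(PBC-8-yl)acetic acid F6, oxalyl chloride its acid chloride F7, and diazomethane the diazoketone 1-diazo-3-(PBC-8-yl)propan-2-one F8. Irradiation of F8 (λ > 300 nm, CH2Cl2, rt) in the presence of excess 18 releases ketene 22 slowly at low concentration, and its [2+2] capture returns to the route at 23.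

3. Step 4. Oxidative addition into the electron-rich di-ortho-alkoxy aryl bromide may be slow, allowing protodebromination or β-hydride loss from the homoenolate. Fallback, setting out from 4: bromine–lithium exchange (n-BuLi, THF, −78 °C) and DMF quench would give 8-formyl-penta-O-benzylcatechin F9. Horner–Wadsworth–Emmons olefination (triethyl phosphonoacetate, NaH, THF) would give ethyl (E)-3-(PBC-8-yl)acrylate F10. Conjugate reduction that spares benzyl ethers (NaBH4, NiCl2·6H2O, MeOH/THF, 0 °C) returns to the route at 6.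

**Further compounds**

F1 | step 14 | triisopropyl(prop-1-yn-1-yloxy)silane | CC#CO[Si](C(C)C)(C(C)C)C(C)C
F2 | step 14 | ring D phenol with C6' OTIPS (C1' CH(OTBS)[(R)-sec-butyl], C2' OBn, C3' CH2–PBC-8-yl, C4' OH, C5' CH3) | CC[C@@H](C)C(O[Si](C)(C)C(C)(C)C)c1c(OCc2ccccc2)c(Cc2c(OCc3ccccc3)cc(OCc3ccccc3)c3c2O[C@H](c2ccc(OCc4ccccc4)c(OCc4ccccc4)c2)[C@@H](OCc2ccccc2)C3)c(O)c(C)c1O[Si](C(C)C)(C(C)C)C(C)C
F3 | step 14 | C4'-O-benzyl ether of F2 | CC[C@@H](C)C(O[Si](C)(C)C(C)(C)C)c1c(OCc2ccccc2)c(Cc2c(OCc3ccccc3)cc(OCc3ccccc3)c3c2O[C@H](c2ccc(OCc4ccccc4)c(OCc4ccccc4)c2)[C@@H](OCc2ccccc2)C3)c(OCc2ccccc2)c(C)c1O[Si](C(C)C)(C(C)C)C(C)C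
F4 | step 14 | C6' phenol carbinol (C1' CH(OH)[(R)-sec-butyl], C2' and C4' OBn, C5' CH3, C6' OH) | CC[C@@H](C)C(O)c1c(OCc2ccccc2)c(Cc2c(OCc3ccccc3)cc(OCc3ccccc3)c3c2O[C@H](c2ccc(OCc4ccccc4)c(OCc4ccccc4)c2)[C@@H](OCc2ccccc2)C3)c(OCc2ccccc2)c(C)c1O
F5 | step 13 | ethyl 2-(PBC-8-yl)acetate | CCOC(=O)Cc1c(OCc2ccccc2)cc(OCc2ccccc2)c2c1O[C@H](c1ccc(OCc3ccccc3)c(OCc3ccccc3)c1)[C@@H](OCc1ccccc1)C2
F6 | step 13 | 2-(PBC-8-yl)acetic acid | OC(=O)Cc1c(OCc2ccccc2)cc(OCc2ccccc2)c2c1O[C@H](c1ccc(OCc3ccccc3)c(OCc3ccccc3)c1)[C@@H](OCc1ccccc1)C2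
F7 | step 13 | 2-(PBC-8-yl)acetyl chloride | ClC(=O)Cc1c(OCc2ccccc2)cc(OCc2ccccc2)c2c1O[C@H](c1ccc(OCc3ccccc3)c(OCc3ccccc3)c1)[C@@H](OCc1ccccc1)C2
F8 | step 13 | 1-diazo-3-(PBC-8-yl)propan-2-one | [N-]=[N+]=CC(=O)Cc1c(OCc2ccccc2)cc(OCc2ccccc2)c2c1O[C@H](c1ccc(OCc3ccccc3)c(OCc3ccccc3)c1)[C@@H](OCc1ccccc1)C2
F9 | step 4 | 8-formyl-penta-O-benzylcatechin | O=Cc1c(OCc2ccccc2)cc(OCc2ccccc2)c2c1O[C@H](c1ccc(OCc3ccccc3)c(OCc3ccccc3)c1)[C@@H](OCc1ccccc1)C2
F10 | step 4 | ethyl (E)-3-(PBC-8-yl)acrylate | CCOC(=O)/C=C/c1c(OCc2ccccc2)cc(OCc2ccccc2)c2c1O[C@H](c1ccc(OCc3ccccc3)c(OCc3ccccc3)c1)[C@@H](OCc1ccccc1)C2
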